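## Analysis of the target

Locants used throughout: C7–C9 for the furofuran half bonded to ring B (the central guaiacyl ring), C7′–C9′ for the half bonded to ring C (the syringyl ring), and C7″–C9″ for the glycerol chain that carries ring A (the terminal guaiacyl ring). The core is a 2,6-diaryl-3,7-dioxabicyclo[3.3.0]octane: two tetrahydrofuran rings share the C8–C8′ bond, are cis-fused, and carry both aryl groups on the convex (exo) face, with configuration 7R,8S,7′R,8′S. O4 of ring B is the ether oxygen of an arylglycerol β-aryl ether whose two centres are erythro (7″R,8″S); they lie too far from the furofuran centres to be controlled by them, so the two stereo-clusters must be set independently. Sensitive groups are the two free phenols (oxidation to quinone methides), the three electron-rich benzylic C–O bonds at C7, C7′ and C7″ (ionisation in acid with epimerisation, and hydrogenolysis), and the benzylic alcohol. The difficulty is that the two aryl groups differ, so the bicycle cannot come from dimerising one phenylpropanoid, while four contiguous centres need absolute control and the hindered secondary aryl ether needs erythro control. The strategy rests on C9 and C9′: both are OCH2 carbons, and at the lactone oxidation level they are the carbonyls of a 3,7-dioxabicyclo[3.3.0]octane-4,8-dione. C8 is then α to the C9 carbonyl and can take the ring B aldehyde carbon as C7 in an aldol reaction, after which O7 acylates C9′ to close the second ring.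

## Retrosynthetic reasoning

**Protecting groups (31 ⇒ 30 ⇒ 29).** The two phenols are carried as benzyl ethers and the 7″,9″-diol as an isopropylidene acetal. The acetal is removed first (29 to 30), while both phenols are still etherified and the benzylic positions are least prone to ionise. Neutral hydrogenolysis is left for the last step (30 to 31).

**Ring ether bonds (29 ⇒ 27 ⇒ 26).** The bonds O7–C9′ and O7′–C9 are cut to give tetraol 27. In the forward sense each benzylic hydroxyl displaces a primary sulfonate, so the C7–O and C7′–O bonds are never broken and all four centres are simply carried over from 27. Raising C9 and C9′ to carbonyls leads back to bis-lactone 26, from which 27 follows by hydride reduction.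

**Key disconnection (26 ⇒ 9 + 21).** The C7–C8 bond (aldol) and the O7–C9′ acyl bond (lactone) are cut, giving paraconic acid 9 and aldehyde 21. This cut is convergent: it divides the molecule into two halves of similar size, each bringing two finished stereocentres, and 21 already carries the complete side chain. The free acid is preferred to an ester because the carboxylate makes C8′–H non-acidic, so enolisation can only occur at C8 and the lactone cannot open by β-elimination. Two points have to be put right in the forward direction:

- The enolate is attacked on the face away from the C8′ carboxylate, so the new arm at C8 is trans to C9′ and cannot reach it.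
- A lithium carboxylate is not acylated by an alkoxide.

The plan therefore accepts the anti aldol on that face, which already gives C7 in the R configuration. O7 is parked as a silyl ether, C8 is re-enolised and protonated from the same open face, which turns the arm cis to C9′, and the ring is then closed with a base-free acyl activation. Anti aldol followed by inversion at C8 amounts to the syn relationship between C8′ and O7, which is the exo aryl isomer.

**Paraconic acid (9 ⇒ 7 ⇒ 5 + 2).** The C7′–C8′ bond is cut by an auxiliary-controlled syn aldol between succinate imide 5 and aldehyde 2. The syn adduct 6 lactonises to the trans lactone 7, and peroxide-mediated removal of the auxiliary gives 9. Imide 5 comes from 3 and 4, and 2 from 1.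

**Aryl ether (21 ⇒ 19 + 20).** The C8″–O(aryl) bond is cut. A nucleophilic aromatic substitution would keep the configuration at C8″ and would need the erythro alcohol, whereas the reliable glycolate aldol delivers the threo series. The bond is therefore made with inversion, by Mitsunobu etherification of the threo alcohol 19 with vanillin 20, which also brings the aldehyde in unprotected.

**Threo alcohol (19 ⇒ 17 ⇒ 16 ⇒ 15 ⇒ 13 + 14).** The C7″–C8″ bond is cut by a syn glycolate aldol of imide 13 with aldehyde 14. O8″ is blocked as an allyl ether, so that the 7″,9″-diol 16 can only form the six-membered acetal 17. The allyl group is removed without hydrogen or oxidant, both of which would endanger the aryl benzyl ether or the electron-rich benzylic acetal carbon. Imide 13 comes from 10 and 11.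

## Alternatives that were turned down

**Alternative 1:** The C7′–C8′ bond is cut. In the forward step Rh2(OAc)4 turns the α-diazo lactone A1 into a carbene at C8′, which inserts into the benzylic C7′–H bond of the syringylmethyl ether and closes the ring containing O9, giving furofuranone A2.
- For: the closure is intramolecular, the cis fusion is enforced by the tether, the C–H bond attacked is both benzylic and α to oxygen, and only one lactone carbonyl remains to be reduced. On certainty of ring fusion this route is stronger than the chosen one.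
- Against: C7′ is created in the insertion transition state with no element that clearly favours the exo aryl group. Diazo transfer to a lactone needs prior activation. The lactone must later be reduced to the ether in two operations. A2 carries ring B only as a silyl-protected phenol, so the erythro aryl ether would have to be built afterwards on an electron-rich phenol, where aromatic substitution is impossible and a second auxiliary sequence would be needed late.
- Comparison: the chosen strategy brings the finished side chain in on the aldehyde and sets C7′ and C8′ from an auxiliary before the annulation.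

**Alternative 2:** The C8–C8′ and C7–O9′ bonds are cut. Cp2TiCl (trivalent titanium, from Cp2TiCl2 and zinc) opens the epoxide of A3 to a C8′ radical, which closes 5-exo onto C8; the benzylic C7 centre is then closed onto O9′ with iodine, giving A4, which is identical with 29.
- For: it is the shortest route, reaches the ether oxidation level directly, needs no lactone reductions and tolerates the ethers present. On step economy it is clearly stronger.
- Against: the C8′ radical is planar, so C8′, C8 and C7 are all set relative to the single C7′ centre in a radical cyclisation and a cation-like closure, and diastereomer mixtures must be expected. A3 also requires an enantiopure, acid-labile, electron-rich aryl epoxy carbinol and its etherification with a cinnamyl unit made from the side-chain aldehyde.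
- Comparison: the chosen strategy is longer but assigns each stereocentre to a defined controlling element.

**Alternative 3:** The C7′–O9 bond is cut. Ag2O (monovalent silver) oxidises the free syringyl phenol of the lariciresinol-type tetrahydrofuran A5 to its para-quinone methide, and the C9 hydroxyl adds to C7′ (5-exo), giving A6.
- For: only the free phenol is oxidised, the conditions are mild, the cis fusion follows from the existing ring, the addition is reversible and so favours the exo aryl group, and A6 is two deprotections from the target with the syringyl phenol already free. In mildness of the last ring closure it is stronger.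
- Against: the problem is moved to A5, a tetrahydrofuran with three contiguous centres and a benzyl branch that needs its own long stereocontrolled synthesis. The quinone methide can also tautomerise to the styrene or add water.
- Comparison: the chosen strategy builds the second ring and two centres in one convergent annulation and then treats both halves of the bicycle by the same reduction and cyclisation.

Key step: step 11

Remark on names: ArC = 4-(benzyloxy)-3,5-dimethoxyphenyl; ArB = 3-methoxy-4-{[(4R,5S)-4-(4-benzyloxy-3-methoxyphenyl)-2,2-dimethyl-1,3-dioxan-5-yl]oxy}phenyl, that is ring B with its acetonide-protected erythro side chain.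
Assumption: 4-(benzyloxy)-3-methoxybenzaldehyde 14, 2-(prop-2-en-1-yloxy)acetic acid 11, both oxazolidinones and methyl 4-chloro-4-oxobutanoate 4 are taken as purchased materials.

## Route

Step 1
Reactants: 1 syringaldehyde (4-hydroxy-3,5-dimethoxybenzaldehyde)
Product: 2 4-(benzyloxy)-3,5-dimethoxybenzaldehyde
Conditions: BnBr, K2CO3, DMF, 60 °C
Reagents that add atoms: benzyl bromide, BrCc1ccccc1
Why: Williamson etherification of the acidic, flanked phenol by SN2 on benzyl bromide; the aldehyde is not touched.

Step 2
Reactants: 3 (R)-4-benzyl-1,3-oxazolidin-2-one; 4 methyl 4-chloro-4-oxobutanoate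
Product: 5 methyl 4-[(4R)-4-benzyl-2-oxo-1,3-oxazolidin-3-yl]-4-oxobutanoate
Conditions: n-BuLi, THF, −78 °C; then 4, −78 → 0 °C
Reagents that add atoms: none
Why: N-acylation of the lithiated oxazolidinone; the acid chloride reacts far faster than the methyl ester, so only the imide is formed.

Step 3
Reactants: 5 succinate imide; 2 aldehyde
Product: 7 (4R)-4-benzyl-3-{[(2R,3R)-2-ArC-5-oxooxolan-3-yl]carbonyl}-1,3-oxazolidin-2-one (trans lactone), via syn-aldol adduct 6 (not isolated)
Conditions: Bu2BOTf, i-Pr2NEt, CH2Cl2, 0 °C; 2, −78 → 0 °C; pH 7 buffer, MeOH, H2O2; then TsOH·H2O (cat.), CH2Cl2, rt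
Reagents that add atoms: none
Why: Evans syn aldol: the boron triflate enolises only the imide CH2 to the Z enolate, and the (R)-benzyl auxiliary directs the aldehyde to the (3R,4R) adduct 6, which sets C8′ and C7′. Acid-catalysed transesterification of the C7′ hydroxyl onto the methyl ester then closes the γ-lactone, the syn adduct giving the trans-2,3-disubstituted ring.

Step 4
Reactants: 7 lactone imide
Product: 9 (2R,3R)-2-ArC-5-oxooxolane-3-carboxylic acid (trans syringyl paraconic acid), via peroxy acid 8 (not isolated)
Conditions: LiOH, H2O2, THF–H2O, 0 °C; Na2SO3; then 1 M HCl to pH 2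
Reagents that add atoms: hydrogen peroxide, OO
Why: Hydroperoxide attacks the exocyclic imide carbonyl selectively and releases the auxiliary; sulfite reduces the peracid. Any lactone opened by hydroxide recloses on acidification, and C8′ is not enolised at the carboxylate stage.

Step 5
Reactants: 10 (S)-4-benzyl-1,3-oxazolidin-2-one; 11 2-(prop-2-en-1-yloxy)acetic acid
Product: 13 (4S)-4-benzyl-3-[2-(prop-2-en-1-yloxy)acetyl]-1,3-oxazolidin-2-one, via mixed pivalic anhydride 12 (not isolated)
Conditions: t-BuCOCl, Et3N, THF, −20 °C; then LiCl, 10, rt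
Reagents that add atoms: none
Why: Mixed-anhydride activation followed by LiCl/amine-mediated N-acylation of the oxazolidinone; attack occurs at the less hindered glycolyl carbonyl.

Step 6
Reactants: 13 glycolate imide; 14 4-(benzyloxy)-3-methoxybenzaldehyde
Product: 15 (4S)-4-benzyl-3-[(2S,3R)-3-(4-benzyloxy-3-methoxyphenyl)-3-hydroxy-2-(prop-2-en-1-yloxy)propanoyl]-1,3-oxazolidin-2-one
Conditions: Bu2BOTf, Et3N, CH2Cl2, −78 → 0 °C; 14, −78 → 0 °C; pH 7 buffer, MeOH, H2O2
Reagents that add atoms: none
Why: Evans syn glycolate aldol through the Z boron enolate; the (S)-auxiliary gives C7″ in its final R configuration and C8″ as the threo epimer, which step 10 inverts.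

Step 7
Reactants: 15 aldol adduct
Product: 16 (1R,2R)-1-(4-benzyloxy-3-methoxyphenyl)-2-(prop-2-en-1-yloxy)propane-1,3-diol
Conditions: LiBH4, MeOH (1 equiv), THF, 0 °C
Reagents that add atoms: none
Why: Reductive cleavage of the imide to the primary alcohol with recovery of the auxiliary; neither centre is epimerisable under these conditions.

Step 8
Reactants: 16 diol
Product: 17 (4R,5R)-4-(4-benzyloxy-3-methoxyphenyl)-2,2-dimethyl-5-(prop-2-en-1-yloxy)-1,3-dioxane (cis)
Conditions: Me2C(OMe)2, PPTS (cat.), CH2Cl2, rt
Reagents that add atoms: 2,2-dimethoxypropane, COC(C)(C)OC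
Why: Acid-catalysed transketalisation; with O8″ blocked only the 1,3-diol is free, so the six-membered acetal forms, with the aryl group equatorial and the allyloxy group axial.

Step 9
Reactants: 17 allyl ether
Product: 19 (4R,5R)-4-(4-benzyloxy-3-methoxyphenyl)-2,2-dimethyl-1,3-dioxan-5-ol (cis), via prop-1-enyl ether 18 (not isolated)
Conditions: [Ir(cod)(PMePh2)2]PF6 (2 mol %, activated with H2), THF, rt; then I2, NaHCO3, THF–H2O, 0 °C
Reagents that add atoms: none
Why: Iridium hydride-catalysed isomerisation of the allyl ether to the (E)-prop-1-enyl ether, then iodonium-induced hydrolysis of the enol ether under bicarbonate buffering. The O–C5 bond is not broken, so the configuration is kept.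

Step 10
Reactants: 19 cis alcohol; 20 vanillin (4-hydroxy-3-methoxybenzaldehyde)
Product: 21 4-{[(4R,5S)-4-(4-benzyloxy-3-methoxyphenyl)-2,2-dimethyl-1,3-dioxan-5-yl]oxy}-3-methoxybenzaldehyde (trans; ring B aldehyde with the protected erythro arylglycerol)
Conditions: PPh3, DIAD, toluene, 0 → 60 °C
Reagents that add atoms: none
Why: Mitsunobu etherification with the acidic phenol of vanillin as pronucleophile; SN2 at C5 with inversion turns the threo (cis) alcohol into the erythro (trans) aryl ether and installs ring B with its free aldehyde. The axial oxyphosphonium group is displaced along the equatorial direction, on which C5 of a 1,3-dioxane has no syn-axial hydrogens.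

Step 11
Reactants: 9 trans syringyl paraconic acid (1.2 equiv); 21 ring B aldehyde
Product: 26 (3R,3aR,6R,6aR)-3-ArB-6-ArC-tetrahydro-1H,3H-furo[3,4-c]furan-1,4-dione (cis-fused bis-lactone with both aryl groups exo), via 8-epi aldolate 22 (not isolated), via 8-epi silyl ether 23 (not isolated), via cis silyl ether 24 (not isolated), via cis hydroxy acid 25 (not isolated)
Conditions: LiN(i-Pr)2 (2.1 equiv), THF, −78 °C; 21, −78 °C; Me3SiCl; LiN(i-Pr)2 (1.5 equiv), −78 → −50 °C; 2,6-di-tert-butyl-4-methylphenol, −78 °C; 10% aq citric acid, rt; then EDC·HCl, CH2Cl2, 0 °C → rt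
Reagents that add atoms: none
Why: Two equivalents of amide base give the carboxylate and lactone-enolate dianion of 9; the carboxylate charge makes C8′–H non-acidic, so C8 is the only enolate carbon and the lactone cannot open by β-elimination. The enolate adds to 21 through a Zimmerman–Traxler chair to form C7–C8: the ring-locked E enolate gives the anti adduct and attack occurs on the face away from the C8′ carboxylate, as in alkylations of paraconic acid dianions, so aldolate 22 has C7 already R but its new arm trans to C9′. That isomer cannot lactonise, and a lithium carboxylate is not acylated by an alkoxide, so O7 is parked as the trimethylsilyl ether 23 and C8 is enolised again, the carboxylate once more protecting C8′. The hindered phenol protonates this enolate from the same open face, a kinetic protonation of a lactone enolate that turns the C7 arm cis to C9′ in 24. Aqueous acid removes the silyl group, and the carbodiimide activates C9′ without base, so that O7 of 25 closes the second γ-lactone by 5-exo-trig acyl substitution; only the cis ring fusion is possible. C7 is thus controlled by the aldol transition state and C8 by the protonation, both steered by the C8′ substituent, and anti aldol followed by inversion at C8 corresponds to the exo aryl group. The closest known reaction type is the aldol-lactonisation of succinate and paraconate enolates with aryl aldehydes to 2,6-diaryl-3,7-dioxabicyclo[3.3.0]octane-4,8-diones. The step needs the silyloxy group β to the second enolate to survive, which the low temperature should secure, and it needs C8′ to stay untouched, which the absence of base during activation secures.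

Step 12
Reactants: 26 bis-lactone
Product: 27 (1R,2S,3S,4R)-1-ArB-4-ArC-2,3-bis(hydroxymethyl)butane-1,4-diol
Conditions: LiAlH4, THF, 0 °C → rt
Reagents that add atoms: none
Why: Hydride reduction of both lactones to the diol level; the acetonide, the aryl ethers and all four centres are inert.

Step 13
Reactants: 27 tetraol
Product: 29 (1R,3aS,4R,6aS)-1-ArB-4-ArC-tetrahydro-1H,3H-furo[3,4-c]furan (dibenzyl ether acetonide of the target), via bis-mesylate 28 (not isolated)
Conditions: MsCl (2.3 equiv), pyridine, 0 °C → rt
Reagents that add atoms: none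
Why: The primary hydroxyls are sulfonylated much faster than the hindered benzylic ones; each benzylic hydroxyl then displaces its 1,4-related primary mesylate in a 5-exo-tet Williamson closure. The C7–O and C7′–O bonds stay intact, so the configuration of 27 is retained.

Step 14
Reactants: 29 acetonide
Product: 30 (1R,2S)-1-(4-benzyloxy-3-methoxyphenyl)-2-{4-[(1R,3aS,4R,6aS)-4-ArC-tetrahydro-1H,3H-furo[3,4-c]furan-1-yl]-2-methoxyphenoxy}propane-1,3-diol
Conditions: AcOH–H2O–THF (3:1:1), 45 °C
Reagents that add atoms: none
Why: Mild acid hydrolysis of the isopropylidene acetal; with both phenols still benzylated the benzylic ethers of the furofuran and C7″ should not ionise under these conditions.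

Step 15
Reactants: 30 dibenzyl ether
Product: 31 (1R,2S)-1-(4-hydroxy-3-methoxyphenyl)-2-{4-[(1R,3aS,4R,6aS)-4-(4-hydroxy-3,5-dimethoxyphenyl)tetrahydro-1H,3H-furo[3,4-c]furan-1-yl]-2-methoxyphenoxy}propane-1,3-diol
Conditions: H2 (1 atm), Pd/C (10%), EtOAc–EtOH, rt
Reagents that add atoms: none
Why: Hydrogenolysis of the two aryl benzyl ethers, which under neutral conditions are cleaved much faster than the benzylic dialkyl ethers and the benzylic alcohol; the reaction is stopped after uptake of two equivalents of hydrogen.

## Compound list

1 | syringaldehyde | COc1cc(C=O)cc(OC)c1O | starting material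
2 | 4-(benzyloxy)-3,5-dimethoxybenzaldehyde | COc1cc(C=O)cc(OC)c1OCc1ccccc1 | intermediate
3 | (R)-4-benzyl-1,3-oxazolidin-2-one | O=C1OC[C@@H](Cc2ccccc2)N1 | starting material
4 | methyl 4-chloro-4-oxobutanoate | COC(=O)CCC(Cl)=O | starting material
5 | methyl 4-[(4R)-4-benzyl-2-oxo-1,3-oxazolidin-3-yl]-4-oxobutanoate | COC(=O)CCC(=O)N1C(=O)OC[C@H]1Cc1ccccc1 | intermediate
6 | methyl (3R,4R)-4-ArC-3-{[(4R)-4-benzyl-2-oxo-1,3-oxazolidin-3-yl]carbonyl}-4-hydroxybutanoate | COC(=O)C[C@@H](C(=O)N1C(=O)OC[C@H]1Cc1ccccc1)[C@@H](O)c1cc(OC)c(OCc2ccccc2)c(OC)c1 | intermediate (not isolated)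
7 | (4R)-4-benzyl-3-{[(2R,3R)-2-ArC-5-oxooxolan-3-yl]carbonyl}-1,3-oxazolidin-2-one | O=C([C@@H]1CC(=O)O[C@H]1c1cc(OC)c(OCc2ccccc2)c(OC)c1)N1C(=O)OC[C@H]1Cc1ccccc1 | intermediate
8 | (2R,3R)-2-ArC-5-oxooxolane-3-carboperoxoic acid | OOC(=O)[C@@H]1CC(=O)O[C@H]1c1cc(OC)c(OCc2ccccc2)c(OC)c1 | intermediate (not isolated)
9 | (2R,3R)-2-ArC-5-oxooxolane-3-carboxylic acid | OC(=O)[C@@H]1CC(=O)O[C@H]1c1cc(OC)c(OCc2ccccc2)c(OC)c1 | intermediate
10 | (S)-4-benzyl-1,3-oxazolidin-2-one | O=C1OC[C@H](Cc2ccccc2)N1 | starting material
11 | 2-(prop-2-en-1-yloxy)acetic acid | C=CCOCC(=O)O | starting material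
12 | 2,2-dimethylpropanoic 2-(prop-2-en-1-yloxy)acetic anhydride | C=CCOCC(=O)OC(=O)C(C)(C)C | intermediate (not isolated)
13 | (4S)-4-benzyl-3-[2-(prop-2-en-1-yloxy)acetyl]-1,3-oxazolidin-2-one | C=CCOCC(=O)N1C(=O)OC[C@@H]1Cc1ccccc1 | intermediate
14 | 4-(benzyloxy)-3-methoxybenzaldehyde | COc1cc(C=O)ccc1OCc1ccccc1 | starting material
15 | (4S)-4-benzyl-3-[(2S,3R)-3-(4-benzyloxy-3-methoxyphenyl)-3-hydroxy-2-(prop-2-en-1-yloxy)propanoyl]-1,3-oxazolidin-2-one | C=CCO[C@H](C(=O)N1C(=O)OC[C@@H]1Cc1ccccc1)[C@H](O)c1ccc(OCc2ccccc2)c(OC)c1 | intermediate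
16 | (1R,2R)-1-(4-benzyloxy-3-methoxyphenyl)-2-(prop-2-en-1-yloxy)propane-1,3-diol | C=CCO[C@H](CO)[C@H](O)c1ccc(OCc2ccccc2)c(OC)c1 | intermediate
17 | (4R,5R)-4-(4-benzyloxy-3-methoxyphenyl)-2,2-dimethyl-5-(prop-2-en-1-yloxy)-1,3-dioxane | C=CCO[C@@H]1COC(C)(C)O[C@@H]1c1ccc(OCc2ccccc2)c(OC)c1 | intermediate
18 | (4R,5R)-4-(4-benzyloxy-3-methoxyphenyl)-2,2-dimethyl-5-[(E)-prop-1-en-1-yloxy]-1,3-dioxane | C/C=C/O[C@@H]1COC(C)(C)O[C@@H]1c1ccc(OCc2ccccc2)c(OC)c1 | intermediate (not isolated)
19 | (4R,5R)-4-(4-benzyloxy-3-methoxyphenyl)-2,2-dimethyl-1,3-dioxan-5-ol | O[C@@H]1COC(C)(C)O[C@@H]1c1ccc(OCc2ccccc2)c(OC)c1 | intermediate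
20 | vanillin | COc1cc(C=O)ccc1O | starting material
21 | 4-{[(4R,5S)-4-(4-benzyloxy-3-methoxyphenyl)-2,2-dimethyl-1,3-dioxan-5-yl]oxy}-3-methoxybenzaldehyde | COc1cc([C@@H](OC(C)(C)OC2)[C@H]2Oc2ccc(C=O)cc2OC)ccc1OCc1ccccc1 | intermediate
22 | (2R,3R,4S)-2-ArC-4-[(R)-ArB(hydroxy)methyl]-5-oxooxolane-3-carboxylic acid, in the flask as dilithium alkoxide carboxylate | COc1cc([C@@H](OC(C)(C)OC2)[C@H]2Oc2ccc([C@H](O)[C@H]3C(=O)O[C@@H](c4cc(OC)c(OCc5ccccc5)c(OC)c4)[C@@H]3C(=O)O)cc2OC)ccc1OCc1ccccc1 | intermediate (not isolated)
23 | (2R,3R,4S)-2-ArC-4-[(R)-ArB(trimethylsilyloxy)methyl]-5-oxooxolane-3-carboxylic acid, in the flask as lithium carboxylate | COc1cc([C@@H](OC(C)(C)OC2)[C@H]2Oc2ccc([C@H](O[Si](C)(C)C)[C@H]3C(=O)O[C@@H](c4cc(OC)c(OCc5ccccc5)c(OC)c4)[C@@H]3C(=O)O)cc2OC)ccc1OCc1ccccc1 | intermediate (not isolated)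
24 | (2R,3R,4R)-2-ArC-4-[(R)-ArB(trimethylsilyloxy)methyl]-5-oxooxolane-3-carboxylic acid, in the flask as lithium carboxylate | COc1cc([C@@H](OC(C)(C)OC2)[C@H]2Oc2ccc([C@H](O[Si](C)(C)C)[C@@H]3C(=O)O[C@@H](c4cc(OC)c(OCc5ccccc5)c(OC)c4)[C@@H]3C(=O)O)cc2OC)ccc1OCc1ccccc1 | intermediate (not isolated)
25 | (2R,3R,4R)-2-ArC-4-[(R)-ArB(hydroxy)methyl]-5-oxooxolane-3-carboxylic acid | COc1cc([C@@H](OC(C)(C)OC2)[C@H]2Oc2ccc([C@H](O)[C@@H]3C(=O)O[C@@H](c4cc(OC)c(OCc5ccccc5)c(OC)c4)[C@@H]3C(=O)O)cc2OC)ccc1OCc1ccccc1 | intermediate (not isolated)
26 | (3R,3aR,6R,6aR)-3-ArB-6-ArC-tetrahydro-1H,3H-furo[3,4-c]furan-1,4-dione | COc1cc([C@@H](OC(C)(C)OC2)[C@H]2Oc2ccc([C@@H]3OC(=O)[C@@H]4[C@H]3C(=O)O[C@H]4c3cc(OC)c(OCc5ccccc5)c(OC)c3)cc2OC)ccc1OCc1ccccc1 | intermediate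
27 | (1R,2S,3S,4R)-1-ArB-4-ArC-2,3-bis(hydroxymethyl)butane-1,4-diol | COc1cc([C@@H](OC(C)(C)OC2)[C@H]2Oc2ccc([C@H](O)[C@H](CO)[C@@H](CO)[C@@H](O)c3cc(OC)c(OCc4ccccc4)c(OC)c3)cc2OC)ccc1OCc1ccccc1 | intermediate
28 | (2S,3S)-2-[(R)-ArB(hydroxy)methyl]-3-[(R)-ArC(hydroxy)methyl]butane-1,4-diyl dimethanesulfonate | COc1cc([C@@H](OC(C)(C)OC2)[C@H]2Oc2ccc([C@H](O)[C@H](COS(C)(=O)=O)[C@@H](COS(C)(=O)=O)[C@@H](O)c3cc(OC)c(OCc4ccccc4)c(OC)c3)cc2OC)ccc1OCc1ccccc1 | intermediate (not isolated)
29 | (1R,3aS,4R,6aS)-1-ArB-4-ArC-tetrahydro-1H,3H-furo[3,4-c]furan | COc1cc([C@@H](OC(C)(C)OC2)[C@H]2Oc2ccc([C@@H]3OC[C@@H]4[C@H]3CO[C@H]4c3cc(OC)c(OCc5ccccc5)c(OC)c3)cc2OC)ccc1OCc1ccccc1 | intermediate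
30 | (1R,2S)-1-(4-benzyloxy-3-methoxyphenyl)-2-{4-[(1R,3aS,4R,6aS)-4-ArC-tetrahydro-1H,3H-furo[3,4-c]furan-1-yl]-2-methoxyphenoxy}propane-1,3-diol | COc1cc([C@@H](O)[C@H](CO)Oc2ccc([C@@H]3OC[C@@H]4[C@H]3CO[C@H]4c3cc(OC)c(OCc5ccccc5)c(OC)c3)cc2OC)ccc1OCc1ccccc1 | intermediate
31 | (1R,2S)-1-(4-hydroxy-3-methoxyphenyl)-2-{4-[(1R,3aS,4R,6aS)-4-(4-hydroxy-3,5-dimethoxyphenyl)tetrahydro-1H,3H-furo[3,4-c]furan-1-yl]-2-methoxyphenoxy}propane-1,3-diol | COc1cc([C@@H](O)[C@H](CO)Oc2ccc([C@@H]3OC[C@@H]4[C@H]3CO[C@H]4c3cc(OC)c(O)c(OC)c3)cc2OC)ccc1O | target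

## Step count and least certain steps

Total: 15 steps. Longest linear sequence: 11 steps (steps 5 to 15, from 10, 11 and 14).

**Step 11 (key step).** Two things are most likely to fail: loss of the silyloxy group by β-elimination from the second enolate, which would give the benzylidene lactone, and incomplete face selectivity in the aldol (anti against syn) or in the protonation at C8. Both enolate operations depend on the same modest steric bias of the C8′ carboxylate, and the second enolate carries a leaving group on an electron-rich benzylic carbon. The fallback gives up the kinetic relay for a thermodynamically driven closure. It sets out from 9 and 21. Acid 9 is esterified with Me3SiCHN2 in toluene–MeOH to methyl (2R,3R)-2-ArC-5-oxooxolane-3-carboxylate F1. Its lithium enolate (LiN(i-Pr)2, 1.05 equiv, THF, −78 °C; the lactone CH2 is deprotonated faster than the hindered ester methine) is combined with 21 and the mixture is warmed to between −20 and 0 °C. The aldolate whose arm is trans to the ester reverts by retro-aldol; the small share formed on the ester face closes irreversibly onto the methyl ester with loss of methoxide, and the material returns to the route at 26. This variant relies on the exo lactonisation being the faster one and on brief exposure to base.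

**Step 10.** Elimination toward the benzylic C4–H, or slow substitution, may compete, because C5 is a secondary carbon flanked by an aryl-bearing carbon and two β-oxygen atoms. The fallback separates activation from displacement. It sets out from 19, which is converted with Tf2O and pyridine in CH2Cl2 at −20 °C into (4R,5R)-4-(4-benzyloxy-3-methoxyphenyl)-2,2-dimethyl-1,3-dioxan-5-yl trifluoromethanesulfonate F2. The weakly basic caesium phenoxide of 20 (Cs2CO3, DMF, 0 °C) then displaces the axial triflate with inversion, and the route is rejoined at 21.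

**Step 13.** Competing attack of one primary hydroxyl on the other primary mesylate (giving a 3,4-disubstituted tetrahydrofuran), or sulfonylation and ionisation of a benzylic hydroxyl, may lower the yield, because four hydroxyls compete and the benzylic positions are electron-rich. The fallback never opens the rings. It sets out from 26, which is reduced with i-Bu2AlH (2.2 equiv, CH2Cl2, −78 °C) to the bis-lactol (3R,3aR,6R,6aR)-3-ArB-6-ArC-tetrahydro-1H,3H-furo[3,4-c]furan-1,4-diol F3. Ionic reduction of both lactol carbons with Et3SiH and BF3·OEt2 in CH2Cl2 at −78 °C, through non-benzylic oxocarbenium ions, returns to the route at 29.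

**Step 9.** Ring iodination of the electron-rich arene or acid-induced opening of the acetonide may accompany the iodine-mediated cleavage of the enol ether. The fallback removes the allyl group reductively instead. It sets out from 17, which is treated with i-Bu2AlH and NiCl2(dppp) (catalytic) in toluene at 0 °C; hydroalumination of the allyl group and β-elimination release propene and the aluminium alkoxide of 19, where the route is rejoined without any new compound.

## Further compounds

F1 | step 11 | methyl (2R,3R)-2-ArC-5-oxooxolane-3-carboxylate | COC(=O)[C@@H]1CC(=O)O[C@H]1c1cc(OC)c(OCc2ccccc2)c(OC)c1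
F2 | step 10 | (4R,5R)-4-(4-benzyloxy-3-methoxyphenyl)-2,2-dimethyl-1,3-dioxan-5-yl trifluoromethanesulfonate | O=S(=O)(O[C@@H]1COC(C)(C)O[C@@H]1c1ccc(OCc2ccccc2)c(OC)c1)C(F)(F)F
F3 | step 13 | (3R,3aR,6R,6aR)-3-ArB-6-ArC-tetrahydro-1H,3H-furo[3,4-c]furan-1,4-diol (lactol carbons as anomer mixture) | COc1cc([C@@H](OC(C)(C)OC2)[C@H]2Oc2ccc([C@@H]3OC(O)[C@@H]4[C@H]3C(O)O[C@H]4c3cc(OC)c(OCc5ccccc5)c(OC)c3)cc2OC)ccc1OCc1ccccc1
F0 | step 9 | none | none
A1 | alternative 1 | trans-3-diazo-4-{[(4-benzyloxy-3,5-dimethoxybenzyl)oxy]methyl}-5-(3-methoxy-4-triisopropylsilyloxyphenyl)oxolan-2-one | COc1cc([C@@H]2OC(=O)C(=[N+]=[N-])[C@H]2COCc2cc(OC)c(OCc3ccccc3)c(OC)c2)ccc1O[Si](C(C)C)(C(C)C)C(C)C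
A2 | alternative 1 | furofuranone with the lactone carbonyl at C9′, ring B as triisopropylsilyl ether | COc1cc([C@@H]2OC(=O)[C@@H]3[C@H]2CO[C@H]3c2cc(OC)c(OCc3ccccc3)c(OC)c2)ccc1O[Si](C(C)C)(C(C)C)C(C)C
A3 | alternative 2 | (E)-3-ArB-prop-2-en-1-yl ether of ArC(oxiran-2-yl)methanol, C7′ as drawn, epoxide carbon unspecified | COc1cc([C@@H](OC(C)(C)OC2)[C@H]2Oc2ccc(/C=C/CO[C@@H](c3cc(OC)c(OCc4ccccc4)c(OC)c3)C3CO3)cc2OC)ccc1OCc1ccccc1
A4 | alternative 2 | dibenzyl ether acetonide of the target, identical with 29 | COc1cc([C@@H](OC(C)(C)OC2)[C@H]2Oc2ccc([C@@H]3OC[C@@H]4[C@H]3CO[C@H]4c3cc(OC)c(OCc5ccccc5)c(OC)c3)cc2OC)ccc1OCc1ccccc1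
A5 | alternative 3 | 2-ArB-3-(hydroxymethyl)-4-(4-hydroxy-3,5-dimethoxybenzyl)tetrahydrofuran of lariciresinol type | COc1cc([C@@H](OC(C)(C)OC2)[C@H]2Oc2ccc([C@@H]3OC[C@@H](Cc4cc(OC)c(O)c(OC)c4)[C@H]3CO)cc2OC)ccc1OCc1ccccc1
A6 | alternative 3 | target as its acetonide and ring A benzyl ether | COc1cc([C@@H](OC(C)(C)OC2)[C@H]2Oc2ccc([C@@H]3OC[C@@H]4[C@H]3CO[C@H]4c3cc(OC)c(O)c(OC)c3)cc2OC)ccc1OCc1ccccc1
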